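**Plan**

- Numbering: ring C1 (exocyclic CH2), C2, C3, C4=C5 (E, methyl on C5), C6, C7, C8 (side chain), C9 (CO2Me); side chain C10 (on C8, carries CH2OAc), C11, C12=C13, C14 (CMe2OH). The ring bond C5–C6 joins the methyl-bearing alkene carbon to a plain C6H2–C7H2 link, so an (E)-C5 vinyl iodide and a vinyl group on C8 can be united by hydroboration and B-alkyl Suzuki–Miyaura coupling.
- Cuts, in retrosynthetic order: acetate C–O; C14–CH3; C12=C13; ring bond C5–C6; C8–C9 together with the ester C–O at C11; C10–C11; C2–C3.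
- Forward: an iodo-acid (C9, C1–C5) and a dienyl carbinol (C6–C8, C10–C12) are esterified, rearranged and methylated; the nine-membered ring, the only ring, then closes at C5–C6; the side chain is finished last.
- Stereochemistry: the C11 carbinol is set by CBS reduction and relayed to C8 (S) and C9 (R) by a chair Ireland–Claisen rearrangement, which also fixes C10=C11. C4=C5 (E) comes from syn hydrozirconation–iodination and is retained in the coupling. C12=C13 (E) comes from a stabilised ylide.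

Key step: step 14

Assumption: the kinetic lithium enolate of the 3-methylidene ester is taken to follow the usual ester rule in THF (α-substituent cis to the alkoxy oxygen). The fallback for step 12 covers the opposite case.

**Route**

Step 1
Reactants: 1 3-methylbut-3-en-1-ol; 2 1-bromobut-2-yne
Product: 4 3-methylideneoct-6-yn-1-ol, via O,C-dilithiated isoprenol 3 (not isolated)
Conditions: n-BuLi (2.1 equiv), TMEDA, Et2O, 0 °C → rt; then 2, THF, −78 °C → 0 °C
Reagents that add atoms: none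
Why: Alkoxide-assisted allylic metalation gives the 2-substituted allyl dianion, whose carbon terminus is alkylated by the propargylic bromide (SN2 alkylation of a dianion), forming C2–C3.

Step 2
Reactants: 4 3-methylideneoct-6-yn-1-ol
Product: 6 (6E)-7-iodo-3-methylideneoct-6-en-1-ol, via alkenylzirconocene 5 (not isolated)
Conditions: Cp2Zr(H)Cl (3 equiv), THF, rt → 45 °C; then I2, THF, 0 °C
Reagents that add atoms: iodine, II
Why: Syn hydrozirconation of the 2-alkyne (the hydroxyl is first tied up as its zirconium alkoxide), equilibration with excess hydride to the methyl-bearing carbon and iodinolysis with retention should give the (E)-2-iodo-2-alkene, the 1,1-disubstituted alkene reacting far more slowly.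

Step 3
Reactants: 6 (6E)-7-iodo-3-methylideneoct-6-en-1-ol
Product: 8 (6E)-7-iodo-3-methylideneoct-6-enoic acid, via aldehyde 7 (not isolated)
Conditions: TEMPO (cat.), PhI(OAc)2, MeCN–H2O, rt
Reagents that add atoms: water, O
Why: Nitroxyl-catalysed oxidation takes the primary alcohol through the aldehyde hydrate to the acid under near-neutral conditions that should neither conjugate the β,γ-alkene nor touch the vinyl iodide.

Step 4
Reactants: 9 but-2-yne-1,4-diol
Product: 10 4-[tert-butyl(dimethyl)silyl]oxybut-2-yn-1-ol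
Conditions: TBSCl (1 equiv), imidazole, DMF, 0 °C, diol in excess
Reagents that add atoms: tert-butyldimethylsilyl chloride, CC(C)(C)[Si](C)(C)Cl
Why: Statistical monosilylation of a symmetrical diol used in excess (silyl ether formation).

Step 5
Reactants: 10 4-[tert-butyl(dimethyl)silyl]oxybut-2-yn-1-ol
Product: 12 (2Z)-4-[tert-butyl(dimethyl)silyl]oxy-3-iodobut-2-en-1-ol, via cyclic alkenylalanate 11 (not isolated)
Conditions: NaAlH2(OCH2CH2OMe)2, Et2O, 0 °C → rt; then EtOAc, then I2, THF, −78 °C → 0 °C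
Reagents that add atoms: iodine, II
Why: Hydroxyl-directed trans-hydroalumination of the propargylic alcohol places hydride on C2 and aluminium on C3 in a five-membered alanate, and iodinolysis with retention gives the (Z)-iodide on the carbon that carries CH2OTBS.

Step 6
Reactants: 12 (2Z)-4-[tert-butyl(dimethyl)silyl]oxy-3-iodobut-2-en-1-ol
Product: 13 (2Z)-4-[tert-butyl(dimethyl)silyl]oxy-3-iodobut-2-enal
Conditions: MnO2, CH2Cl2, rt
Reagents that add atoms: none
Why: Allylic oxidation with MnO2 is neutral and should preserve the (Z)-β-iodo enal geometry.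

Step 7
Reactants: 13 (2Z)-4-[tert-butyl(dimethyl)silyl]oxy-3-iodobut-2-enal
Product: 14 tert-butyl-[(2Z)-2-iodopenta-2,4-dienoxy]-dimethylsilane
Conditions: Ph3PCH3Br, NaN(SiMe3)2, THF, −78 °C → 0 °C
Reagents that add atoms: methyltriphenylphosphonium bromide, C[P+](c1ccccc1)(c1ccccc1)c1ccccc1.[Br-]
Why: Wittig methylenation of the aldehyde gives the 2-iodo-1,3-diene without disturbing the C–I bond or the alkene geometry.

Step 8
Reactants: 14 tert-butyl-[(2Z)-2-iodopenta-2,4-dienoxy]-dimethylsilane; 15 2-[(4-methoxyphenyl)methoxy]acetaldehyde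
Product: 16 rac-(3Z)-3-[[tert-butyl(dimethyl)silyl]oxymethyl]-1-[(4-methoxyphenyl)methoxy]hexa-3,5-dien-2-ol
Conditions: CrCl2 (excess), NiCl2 (cat.), DMSO, rt
Reagents that add atoms: none
Why: Nozaki–Hiyama–Kishi coupling forms C10–C11 with retention of the iodide geometry and tolerates the allylic silyl ether, which an alkenyllithium might eliminate; the carbinol forms as the racemate.

Step 9
Reactants: 16 rac-(3Z)-3-[[tert-butyl(dimethyl)silyl]oxymethyl]-1-[(4-methoxyphenyl)methoxy]hexa-3,5-dien-2-ol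
Product: 17 (3Z)-3-[[tert-butyl(dimethyl)silyl]oxymethyl]-1-[(4-methoxyphenyl)methoxy]hexa-3,5-dien-2-one
Conditions: Dess–Martin periodinane, NaHCO3, CH2Cl2, 0 °C; used at once
Reagents that add atoms: none
Why: Buffered Dess–Martin oxidation of the secondary allylic alcohol is fast and mild; the cis-dienone is not stored.

Step 10
Reactants: 17 (3Z)-3-[[tert-butyl(dimethyl)silyl]oxymethyl]-1-[(4-methoxyphenyl)methoxy]hexa-3,5-dien-2-one
Product: 18 (2S,3Z)-3-[[tert-butyl(dimethyl)silyl]oxymethyl]-1-[(4-methoxyphenyl)methoxy]hexa-3,5-dien-2-ol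
Conditions: (S)-2-methyl-CBS-oxazaborolidine (cat.), catecholborane, toluene, −78 °C
Reagents that add atoms: none
Why: Corey–Bakshi–Shibata reduction with the α-branched dienyl group as the large and CH2OPMB as the small substituent should deliver hydride to the face that gives the (S)-carbinol, and catecholborane at this temperature should not hydroborate the diene.

Step 11
Reactants: 8 (6E)-7-iodo-3-methylideneoct-6-enoic acid; 18 (2S,3Z)-3-[[tert-butyl(dimethyl)silyl]oxymethyl]-1-[(4-methoxyphenyl)methoxy]hexa-3,5-dien-2-ol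
Product: 19 [(2S,3Z)-3-[[tert-butyl(dimethyl)silyl]oxymethyl]-1-[(4-methoxyphenyl)methoxy]hexa-3,5-dien-2-yl] (6E)-7-iodo-3-methylideneoct-6-enoate
Conditions: DCC, DMAP (cat.), CH2Cl2, −20 °C → 0 °C
Reagents that add atoms: none
Why: Steglich esterification at low temperature with little DMAP limits migration of the β,γ-alkene into conjugation and acylates oxygen without touching the carbinol centre.

Step 12
Reactants: 19 [(2S,3Z)-3-[[tert-butyl(dimethyl)silyl]oxymethyl]-1-[(4-methoxyphenyl)methoxy]hexa-3,5-dien-2-yl] (6E)-7-iodo-3-methylideneoct-6-enoate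
Product: 22 (2R,3S,4Z)-4-[[tert-butyl(dimethyl)silyl]oxymethyl]-3-ethenyl-2-[(5E)-6-iodohepta-1,5-dien-2-yl]-6-[(4-methoxyphenyl)methoxy]hex-4-enoic acid, via trimethylsilyl ketene acetal 20 (not isolated), via trimethylsilyl ester 21 (not isolated)
Conditions: lithium diisopropylamide, Me3SiCl–Et3N, THF, −78 °C → rt; then dilute aq. citric acid
Reagents that add atoms: none
Why: Ireland–Claisen rearrangement: kinetic enolisation with in-situ silylation gives the ketene acetal with the C1 chain cis to the allylic oxygen, and the chair [3,3] shift with CH2OPMB equatorial, the cis vinyl group axial on C8 and the C1 chain axial on C9 transfers the (S)-carbinol centre to C8 (S) and C9 (R) and sets C10=C11 with C12 trans to C8.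

Step 13
Reactants: 22 (2R,3S,4Z)-4-[[tert-butyl(dimethyl)silyl]oxymethyl]-3-ethenyl-2-[(5E)-6-iodohepta-1,5-dien-2-yl]-6-[(4-methoxyphenyl)methoxy]hex-4-enoic acid
Product: 23 methyl (2R,3S,4Z)-4-[[tert-butyl(dimethyl)silyl]oxymethyl]-3-ethenyl-2-[(5E)-6-iodohepta-1,5-dien-2-yl]-6-[(4-methoxyphenyl)methoxy]hex-4-enoate
Conditions: Me3SiCHN2, MeOH–toluene, 0 °C
Reagents that add atoms: trimethylsilyldiazomethane, C[Si](C)(C)C=[N+]=[N-]
Why: O-Methylation of the carboxylic acid with the diazoalkane is neutral, so C9 should not epimerise and the C1 methylene should not move into conjugation.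

Step 14
Reactants: 23 methyl (2R,3S,4Z)-4-[[tert-butyl(dimethyl)silyl]oxymethyl]-3-ethenyl-2-[(5E)-6-iodohepta-1,5-dien-2-yl]-6-[(4-methoxyphenyl)methoxy]hex-4-enoate
Product: 25 methyl (1R,2S,5E)-2-[(2Z)-1-[tert-butyl(dimethyl)silyl]oxy-4-[(4-methoxyphenyl)methoxy]but-2-en-2-yl]-5-methyl-9-methylidenecyclonon-5-ene-1-carboxylate, via B-alkyl-9-BBN 24 (not isolated)
Conditions: 9-BBN (1.2 equiv), THF, 0 °C → rt; then slow addition to PdCl2(dppf) (cat.), AsPh3, Cs2CO3, DMF–THF–H2O, 50 °C, high dilution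
Reagents that add atoms: none
Why: 9-BBN adds anti-Markovnikov to the only monosubstituted alkene (C6=C7), the C1 methylene being screened by the C9 methine and deactivated by the allylic ester, so boron ends on C6; zerovalent palladium then inserts into the C5–I bond with retention, the base-activated borane transfers its primary alkyl group, and reductive elimination forms C5–C6. The closest known reaction type is the intramolecular B-alkyl Suzuki–Miyaura macrocyclisation used for medium and large carbocycles that hold a trisubstituted E alkene. The nine-membered ring closes in the reductive elimination from a ten-membered palladacycle, leaving C4=C5 endocyclic, and slow addition at high dilution favours this over intermolecular coupling. No stereocentre is formed: C8 and C9 are spectators and the E geometry of C4=C5 is carried over from the vinyl iodide. The step needs site-selective hydroboration and survival of the epimerisable C9 ester, which the alkene substitution pattern, a near-stoichiometric amount of borane and the mild carbonate base should secure.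

Step 15
Reactants: 25 methyl (1R,2S,5E)-2-[(2Z)-1-[tert-butyl(dimethyl)silyl]oxy-4-[(4-methoxyphenyl)methoxy]but-2-en-2-yl]-5-methyl-9-methylidenecyclonon-5-ene-1-carboxylate
Product: 26 methyl (1R,2S,5E)-2-[(2Z)-1-[tert-butyl(dimethyl)silyl]oxy-4-hydroxybut-2-en-2-yl]-5-methyl-9-methylidenecyclonon-5-ene-1-carboxylate
Conditions: DDQ, CH2Cl2–pH 7 buffer, 0 °C
Reagents that add atoms: none
Why: Oxidative cleavage of the PMB ether by DDQ spares the TBS ether, the ester and the unactivated alkenes, and the freed C12 hydroxyl cannot reach the ester because it is trans to C8.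

Step 16
Reactants: 26 methyl (1R,2S,5E)-2-[(2Z)-1-[tert-butyl(dimethyl)silyl]oxy-4-hydroxybut-2-en-2-yl]-5-methyl-9-methylidenecyclonon-5-ene-1-carboxylate
Product: 27 methyl (1R,2S,5E)-2-[(2Z)-1-[tert-butyl(dimethyl)silyl]oxy-4-oxobut-2-en-2-yl]-5-methyl-9-methylidenecyclonon-5-ene-1-carboxylate
Conditions: MnO2, CH2Cl2, rt
Reagents that add atoms: none
Why: Allylic oxidation with MnO2 gives the enal, whose geometry (CHO trans to the bulky C8) is already the thermodynamically preferred one.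

Step 17
Reactants: 27 methyl (1R,2S,5E)-2-[(2Z)-1-[tert-butyl(dimethyl)silyl]oxy-4-oxobut-2-en-2-yl]-5-methyl-9-methylidenecyclonon-5-ene-1-carboxylate; 28 1-(triphenyl-λ5-phosphanylidene)propan-2-one
Product: 29 methyl (1R,2S,5E)-2-[(2Z,4E)-1-[tert-butyl(dimethyl)silyl]oxy-6-oxohepta-2,4-dien-2-yl]-5-methyl-9-methylidenecyclonon-5-ene-1-carboxylate
Conditions: toluene, 60 °C
Reagents that add atoms: none
Why: Wittig reaction with the stabilised acetonyl ylide should form the C12=C13 alkene E-selectively and is not basic enough to disturb C9.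

Step 18
Reactants: 29 methyl (1R,2S,5E)-2-[(2Z,4E)-1-[tert-butyl(dimethyl)silyl]oxy-6-oxohepta-2,4-dien-2-yl]-5-methyl-9-methylidenecyclonon-5-ene-1-carboxylate
Product: 30 methyl (1R,2S,5E)-2-[(2Z,4E)-1-[tert-butyl(dimethyl)silyl]oxy-6-hydroxy-6-methylhepta-2,4-dien-2-yl]-5-methyl-9-methylidenecyclonon-5-ene-1-carboxylate
Conditions: MeTi(OiPr)3 (from MeLi and ClTi(OiPr)3), THF, −20 °C → rt
Reagents that add atoms: methyltitanium triisopropoxide, C[Ti](OC(C)C)(OC(C)C)OC(C)C
Why: 1,2-Addition of the non-basic, ketone-selective organotitanium reagent to the methyl ketone should give the tertiary alcohol while leaving the methyl ester and the acidic C9–H alone.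

Step 19
Reactants: 30 methyl (1R,2S,5E)-2-[(2Z,4E)-1-[tert-butyl(dimethyl)silyl]oxy-6-hydroxy-6-methylhepta-2,4-dien-2-yl]-5-methyl-9-methylidenecyclonon-5-ene-1-carboxylate
Product: 31 methyl (1R,2S,5E)-2-[(2Z,4E)-1,6-dihydroxy-6-methylhepta-2,4-dien-2-yl]-5-methyl-9-methylidenecyclonon-5-ene-1-carboxylate
Conditions: Bu4NF, AcOH, THF, 0 °C; crude diol taken on at once
Reagents that add atoms: none
Why: Fluoride cleavage of the primary TBS ether buffered with acetic acid avoids both ionisation of the tertiary dienylic alcohol and base-promoted lactonisation of the freed hydroxyl onto the C9 ester.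

Step 20
Reactants: 31 methyl (1R,2S,5E)-2-[(2Z,4E)-1,6-dihydroxy-6-methylhepta-2,4-dien-2-yl]-5-methyl-9-methylidenecyclonon-5-ene-1-carboxylate
Product: 32 methyl (1R,2S,5E)-2-[(2Z,4E)-1-acetyloxy-6-hydroxy-6-methylhepta-2,4-dien-2-yl]-5-methyl-9-methylidenecyclonon-5-ene-1-carboxylate
Conditions: Ac2O, pyridine, CH2Cl2, 0 °C
Reagents that add atoms: acetic anhydride, CC(=O)OC(C)=O
Why: O-Acetylation without DMAP is selective for the primary alcohol over the tertiary one and gives the target.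

**Compound list**

1 | 3-methylbut-3-en-1-ol | C=C(C)CCO | starting material
2 | 1-bromobut-2-yne | CC#CCBr | starting material
3 | lithium 3-(lithiomethyl)but-3-en-1-olate (O,C-dilithiated 1) | [Li]CC(=C)CCO[Li] | intermediate
4 | 3-methylideneoct-6-yn-1-ol | CC#CCCC(=C)CCO | intermediate
5 | (6E)-alkenylzirconocene from 4: Cp2Zr(Cl) on C7 and on the alkoxide oxygen (Cp drawn σ-bound) | C/C(=C\CCC(=C)CCO[Zr](Cl)(C1C=CC=C1)C1C=CC=C1)[Zr](Cl)(C1C=CC=C1)C1C=CC=C1 | intermediate
6 | (6E)-7-iodo-3-methylideneoct-6-en-1-ol | C/C(I)=C\CCC(=C)CCO | intermediate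
7 | (6E)-7-iodo-3-methylideneoct-6-enal | C/C(I)=C\CCC(=C)CC=O | intermediate
8 | (6E)-7-iodo-3-methylideneoct-6-enoic acid | C/C(I)=C\CCC(=C)CC(=O)O | intermediate
9 | but-2-yne-1,4-diol | OCC#CCO | starting material
10 | 4-[tert-butyl(dimethyl)silyl]oxybut-2-yn-1-ol | CC(C)(C)[Si](C)(C)OCC#CCO | intermediate
11 | sodium salt of the five-membered oxa-alanate (Al on C3, two 2-methoxyethoxy ligands) | [Na+].COCCO[Al-]1(OCCOC)OCC=C1CO[Si](C)(C)C(C)(C)C | intermediate
12 | (2Z)-4-[tert-butyl(dimethyl)silyl]oxy-3-iodobut-2-en-1-ol | CC(C)(C)[Si](C)(C)OC/C(I)=C/CO | intermediate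
13 | (2Z)-4-[tert-butyl(dimethyl)silyl]oxy-3-iodobut-2-enal | CC(C)(C)[Si](C)(C)OC/C(I)=C/C=O | intermediate
14 | tert-butyl-[(2Z)-2-iodopenta-2,4-dienoxy]-dimethylsilane | CC(C)(C)[Si](C)(C)OC/C(I)=C/C=C | intermediate
15 | 2-[(4-methoxyphenyl)methoxy]acetaldehyde | COc1ccc(COCC=O)cc1 | starting material
16 | rac-(3Z)-3-[[tert-butyl(dimethyl)silyl]oxymethyl]-1-[(4-methoxyphenyl)methoxy]hexa-3,5-dien-2-ol | C=C/C=C(/CO[Si](C)(C)C(C)(C)C)C(O)COCc1ccc(OC)cc1 | intermediate
17 | (3Z)-3-[[tert-butyl(dimethyl)silyl]oxymethyl]-1-[(4-methoxyphenyl)methoxy]hexa-3,5-dien-2-one | C=C/C=C(/CO[Si](C)(C)C(C)(C)C)C(=O)COCc1ccc(OC)cc1 | intermediate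
18 | (2S,3Z)-3-[[tert-butyl(dimethyl)silyl]oxymethyl]-1-[(4-methoxyphenyl)methoxy]hexa-3,5-dien-2-ol | C=C/C=C(/CO[Si](C)(C)C(C)(C)C)[C@H](O)COCc1ccc(OC)cc1 | intermediate
19 | [(2S,3Z)-3-[[tert-butyl(dimethyl)silyl]oxymethyl]-1-[(4-methoxyphenyl)methoxy]hexa-3,5-dien-2-yl] (6E)-7-iodo-3-methylideneoct-6-enoate | C=C/C=C(/CO[Si](C)(C)C(C)(C)C)[C@H](OC(=O)CC(=C)CC/C=C(\C)I)COCc1ccc(OC)cc1 | intermediate
20 | trimethylsilyl ketene acetal of 19 (C1 chain cis to the allylic oxygen) | C=C/C=C(/CO[Si](C)(C)C(C)(C)C)[C@H](O/C(O[Si](C)(C)C)=C\C(=C)CC/C=C(\C)I)COCc1ccc(OC)cc1 | intermediate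
21 | trimethylsilyl ester of acid 22 | C=C[C@H](/C(=C/COCc1ccc(OC)cc1)CO[Si](C)(C)C(C)(C)C)[C@H](C(=C)CC/C=C(\C)I)C(=O)O[Si](C)(C)C | intermediate
22 | (2R,3S,4Z)-4-[[tert-butyl(dimethyl)silyl]oxymethyl]-3-ethenyl-2-[(5E)-6-iodohepta-1,5-dien-2-yl]-6-[(4-methoxyphenyl)methoxy]hex-4-enoic acid | C=C[C@H](/C(=C/COCc1ccc(OC)cc1)CO[Si](C)(C)C(C)(C)C)[C@H](C(=C)CC/C=C(\C)I)C(=O)O | intermediate
23 | methyl (2R,3S,4Z)-4-[[tert-butyl(dimethyl)silyl]oxymethyl]-3-ethenyl-2-[(5E)-6-iodohepta-1,5-dien-2-yl]-6-[(4-methoxyphenyl)methoxy]hex-4-enoate | C=C[C@H](/C(=C/COCc1ccc(OC)cc1)CO[Si](C)(C)C(C)(C)C)[C@H](C(=C)CC/C=C(\C)I)C(=O)OC | intermediate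
24 | B-alkyl-9-borabicyclo[3.3.1]nonane from 23 (boron on C6, the former vinyl terminus) | C1CC2CCCC(C1)B2CC[C@H](/C(=C/COCc1ccc(OC)cc1)CO[Si](C)(C)C(C)(C)C)[C@H](C(=C)CC/C=C(\C)I)C(=O)OC | intermediate
25 | methyl (1R,2S,5E)-2-[(2Z)-1-[tert-butyl(dimethyl)silyl]oxy-4-[(4-methoxyphenyl)methoxy]but-2-en-2-yl]-5-methyl-9-methylidenecyclonon-5-ene-1-carboxylate | C=C1CC/C=C(\C)CC[C@H](/C(=C/COCc2ccc(OC)cc2)CO[Si](C)(C)C(C)(C)C)[C@H]1C(=O)OC | intermediate
26 | methyl (1R,2S,5E)-2-[(2Z)-1-[tert-butyl(dimethyl)silyl]oxy-4-hydroxybut-2-en-2-yl]-5-methyl-9-methylidenecyclonon-5-ene-1-carboxylate | C=C1CC/C=C(\C)CC[C@H](/C(=C/CO)CO[Si](C)(C)C(C)(C)C)[C@H]1C(=O)OC | intermediate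
27 | methyl (1R,2S,5E)-2-[(2Z)-1-[tert-butyl(dimethyl)silyl]oxy-4-oxobut-2-en-2-yl]-5-methyl-9-methylidenecyclonon-5-ene-1-carboxylate | C=C1CC/C=C(\C)CC[C@H](/C(=C/C=O)CO[Si](C)(C)C(C)(C)C)[C@H]1C(=O)OC | intermediate
28 | 1-(triphenyl-λ5-phosphanylidene)propan-2-one | CC(=O)C=P(c1ccccc1)(c1ccccc1)c1ccccc1 | starting material
29 | methyl (1R,2S,5E)-2-[(2Z,4E)-1-[tert-butyl(dimethyl)silyl]oxy-6-oxohepta-2,4-dien-2-yl]-5-methyl-9-methylidenecyclonon-5-ene-1-carboxylate | C=C1CC/C=C(\C)CC[C@H](/C(=C/C=C/C(C)=O)CO[Si](C)(C)C(C)(C)C)[C@H]1C(=O)OC | intermediate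
30 | methyl (1R,2S,5E)-2-[(2Z,4E)-1-[tert-butyl(dimethyl)silyl]oxy-6-hydroxy-6-methylhepta-2,4-dien-2-yl]-5-methyl-9-methylidenecyclonon-5-ene-1-carboxylate | C=C1CC/C=C(\C)CC[C@H](/C(=C/C=C/C(C)(C)O)CO[Si](C)(C)C(C)(C)C)[C@H]1C(=O)OC | intermediate
31 | methyl (1R,2S,5E)-2-[(2Z,4E)-1,6-dihydroxy-6-methylhepta-2,4-dien-2-yl]-5-methyl-9-methylidenecyclonon-5-ene-1-carboxylate | C=C1CC/C=C(\C)CC[C@H](/C(=C/C=C/C(C)(C)O)CO)[C@H]1C(=O)OC | intermediate
32 | methyl (1R,2S,5E)-2-[(2Z,4E)-1-acetyloxy-6-hydroxy-6-methylhepta-2,4-dien-2-yl]-5-methyl-9-methylidenecyclonon-5-ene-1-carboxylate | C=C1CC/C=C(\C)CC[C@H](/C(=C/C=C/C(C)(C)O)COC(C)=O)[C@H]1C(=O)OC | target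

**Step count and risks**

Total: 20 steps. Longest linear sequence: 17 steps (steps 4–20, from but-2-yne-1,4-diol).

Steps most likely to fail:

1. Step 14. The borane may also add to the C1 methylene, which 9-BBN distinguishes from the vinyl group only moderately. Intermolecular coupling may outrun closure of the strained (E)-cyclononene. The aqueous carbonate may slowly epimerise or conjugate the C9 ester. The fallback sets out from 23 and comes back at 25, forming the same C5–C6 bond without base. Disiamylborane, which discriminates far more strongly between mono- and 1,1-disubstituted alkenes, hydroborates the vinyl group to the disiamyl alkylborane F1. Oxidation with NaBO3·4H2O gives the primary alcohol F2, which is converted without delay (I2, PPh3, imidazole) into the primary iodide F3. Zinc dust (LiCl, THF) inserts only into the sp3 C–I bond to give the alkylzinc iodide F4. Slow addition of F4 to Pd(PPh3)4 in THF closes the ring by intramolecular Negishi coupling with the vinyl iodide, giving 25.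

2. Step 12. Enolisation of the doubly activated β,γ-unsaturated ester may give the ketene acetal with the C1 chain trans to the allylic oxygen, or a mixture, which leads to the C9 epimer. The fallback sets out from 17 and comes back at 22, pairing the opposite enolate geometry with the opposite alkene geometry. A trace of iodine in CH2Cl2 under visible light equilibrates 17 to the more stable (3E)-dienone F5. (R)-2-Methyl-CBS-oxazaborolidine with catecholborane reduces F5 to the (2R,3E)-carbinol F6, and DCC with catalytic DMAP joins F6 to acid 8 as ester F7. Enolisation with lithium diisopropylamide in THF–DMPU and silylation with Me3SiCl gives the ketene acetal F8 with the chain trans to the allylic oxygen. F8 rearranges through the chair in which the vinyl group on C8, the C1 chain on C9 and CH2OPMB are all equatorial, giving silyl ester 21 and, after mild acid work-up, acid 22.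

3. Step 10. The cis-dienone 17 may undergo oxa-6π electrocyclisation or Z-to-E isomerisation before it is reduced, and face discrimination between CH2OPMB and the dienyl group may be incomplete. The fallback sets out from racemic 16 and comes back at 18 without passing through the ketone. Esterification with (S)-2-methoxy-2-phenylacetic acid (DCC, DMAP) gives the diastereomeric esters F9 (from the 2S alcohol) and F10 (from the 2R alcohol), which are separated by chromatography. Methanolysis of F9 (K2CO3, MeOH) returns 18.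

**Further compounds**

F1 | step 14 | methyl (2R,3S,4Z)-3-[2-[bis(3-methylbutan-2-yl)boranyl]ethyl]-4-[[tert-butyl(dimethyl)silyl]oxymethyl]-2-[(5E)-6-iodohepta-1,5-dien-2-yl]-6-[(4-methoxyphenyl)methoxy]hex-4-enoate | CC(C)C(C)B(CC[C@H](/C(=C/COCc1ccc(OC)cc1)CO[Si](C)(C)C(C)(C)C)[C@H](C(=C)CC/C=C(\C)I)C(=O)OC)C(C)C(C)C
F2 | step 14 | methyl (2R,3S,4Z)-4-[[tert-butyl(dimethyl)silyl]oxymethyl]-3-(2-hydroxyethyl)-2-[(5E)-6-iodohepta-1,5-dien-2-yl]-6-[(4-methoxyphenyl)methoxy]hex-4-enoate | OCC[C@H](/C(=C/COCc1ccc(OC)cc1)CO[Si](C)(C)C(C)(C)C)[C@H](C(=C)CC/C=C(\C)I)C(=O)OC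
F3 | step 14 | methyl (2R,3S,4Z)-4-[[tert-butyl(dimethyl)silyl]oxymethyl]-3-(2-iodoethyl)-2-[(5E)-6-iodohepta-1,5-dien-2-yl]-6-[(4-methoxyphenyl)methoxy]hex-4-enoate | ICC[C@H](/C(=C/COCc1ccc(OC)cc1)CO[Si](C)(C)C(C)(C)C)[C@H](C(=C)CC/C=C(\C)I)C(=O)OC
F4 | step 14 | alkylzinc iodide from F3 (zinc on C6, vinyl iodide intact) | I[Zn]CC[C@H](/C(=C/COCc1ccc(OC)cc1)CO[Si](C)(C)C(C)(C)C)[C@H](C(=C)CC/C=C(\C)I)C(=O)OC
F5 | step 12 | (3E)-3-[[tert-butyl(dimethyl)silyl]oxymethyl]-1-[(4-methoxyphenyl)methoxy]hexa-3,5-dien-2-one | C=C/C=C(\CO[Si](C)(C)C(C)(C)C)C(=O)COCc1ccc(OC)cc1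
F6 | step 12 | (2R,3E)-3-[[tert-butyl(dimethyl)silyl]oxymethyl]-1-[(4-methoxyphenyl)methoxy]hexa-3,5-dien-2-ol | C=C/C=C(\CO[Si](C)(C)C(C)(C)C)[C@@H](O)COCc1ccc(OC)cc1
F7 | step 12 | [(2R,3E)-3-[[tert-butyl(dimethyl)silyl]oxymethyl]-1-[(4-methoxyphenyl)methoxy]hexa-3,5-dien-2-yl] (6E)-7-iodo-3-methylideneoct-6-enoate | C=C/C=C(\CO[Si](C)(C)C(C)(C)C)[C@@H](OC(=O)CC(=C)CC/C=C(\C)I)COCc1ccc(OC)cc1
F8 | step 12 | trimethylsilyl ketene acetal of F7 (C1 chain trans to the allylic oxygen) | C=C/C=C(\CO[Si](C)(C)C(C)(C)C)[C@@H](O/C(O[Si](C)(C)C)=C/C(=C)CC/C=C(\C)I)COCc1ccc(OC)cc1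
F9 | step 10 | [(2S,3Z)-3-[[tert-butyl(dimethyl)silyl]oxymethyl]-1-[(4-methoxyphenyl)methoxy]hexa-3,5-dien-2-yl] (2S)-2-methoxy-2-phenylacetate | C=C/C=C(/CO[Si](C)(C)C(C)(C)C)[C@H](OC(=O)[C@@H](OC)c1ccccc1)COCc1ccc(OC)cc1
F10 | step 10 | [(2R,3Z)-3-[[tert-butyl(dimethyl)silyl]oxymethyl]-1-[(4-methoxyphenyl)methoxy]hexa-3,5-dien-2-yl] (2S)-2-methoxy-2-phenylacetate | C=C/C=C(/CO[Si](C)(C)C(C)(C)C)[C@@H](OC(=O)[C@@H](OC)c1ccccc1)COCc1ccc(OC)cc1
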